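The route rests on cutting the C7''–C8'' bond between the two oxygen-bearing sp3 carbons of the side chain. The key step exploits the 1,3-relationship of O-7'' and O-9''. C9'' is raised temporarily to an N-acyloxazolidinone. C8'', already bound through O-4' to ring B of the complete, benzyl-protected flavone (rings A–C), then becomes a (Z)-boron enolate. Its Evans syn-aldol addition to 4-(benzyloxy)benzaldehyde unites both halves and sets C7'' and C8'' (threo, S,S) in one operation. The precursor is the (R)-4-benzyloxazolidinone imide of the flavone-4'-oxyacetic acid. Borohydride then returns C9'' to the alcohol level and releases the auxiliary, and hydrogenolysis frees the three phenols.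

Key step: step 6

Assumption: C7'' is the benzylic carbinol carbon, C8'' the aryloxy-bearing carbon and C9'' the CH2OH carbon. (7''S,8''S) is the threo isomer, syn in the zigzag C9''–C8''–C7''–aryl.

Step 1
Reactants: 1 2',4',6'-trihydroxyacetophenone
Product: 2 1-[2,4-bis(benzyloxy)-6-hydroxyphenyl]ethan-1-one
Conditions: BnBr (2.1 equiv), K2CO3, acetone, reflux
Reagents that add atoms: benzyl bromide, BrCc1ccccc1
Why: Williamson ether synthesis in which two phenols are alkylated, while the remaining ortho-OH is locked in a hydrogen bond to the acetyl C=O and should stay free with two equivalents of halide.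

Step 2
Reactants: 3 syringaldehyde; 4 ethyl bromoacetate
Product: 5 ethyl 2-(4-formyl-2,6-dimethoxyphenoxy)acetate
Conditions: K2CO3, DMF, 60 °C
Reagents that add atoms: none
Why: Williamson ether synthesis (SN2) of the acidic syringyl phenoxide on a very reactive α-halo ester, which installs the future C8''–C9'' unit on O-4' without creating a stereocentre.

Step 3
Reactants: 2 1-[2,4-bis(benzyloxy)-6-hydroxyphenyl]ethan-1-one; 5 ethyl 2-(4-formyl-2,6-dimethoxyphenoxy)acetate
Product: 7 2-(4-{(E)-3-[2,4-bis(benzyloxy)-6-hydroxyphenyl]-3-oxoprop-1-en-1-yl}-2,6-dimethoxyphenoxy)acetic acid (chalcone acid), via potassium formylaryloxyacetate 6 (not isolated)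
Conditions: KOH (50% aq), EtOH, rt; then 2 M HCl
Reagents that add atoms: potassium hydroxide, [K+].[OH-] (oxygen of the new CO2H group; potassium only in 6)
Why: Claisen–Schmidt condensation in which hydroxide first saponifies the ester, the remote non-conjugated carboxylate leaves the aldehyde reactive, and E1cB dehydration should give the thermodynamically favoured (E)-enone.

Step 4
Reactants: 7 chalcone acid
Product: 9 2-{4-[5,7-bis(benzyloxy)-4-oxo-4H-chromen-2-yl]-2,6-dimethoxyphenoxy}acetic acid (flavone acid), via flavanone acid 8 (not isolated)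
Conditions: I2 (10 mol %), DMSO, 120 °C
Reagents that add atoms: none
Why: Iodine/DMSO oxidative cyclisation of a 2'-hydroxychalcone, in which oxa-Michael closure to the flavanone, α-iodination and loss of HI form the pyranone ring C, DMSO re-oxidises HI, and the benzyl ethers and the acid should persist.

Step 5
Reactants: 9 flavone acid; 10 (R)-4-benzyloxazolidin-2-one
Product: 12 (R)-4-benzyl-3-(2-{4-[5,7-bis(benzyloxy)-4-oxo-4H-chromen-2-yl]-2,6-dimethoxyphenoxy}acetyl)oxazolidin-2-one, via mixed pivalic anhydride 11 (not isolated)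
Conditions: PivCl, Et3N, THF, −20 °C; then LiCl, 10, −20 °C → rt
Reagents that add atoms: pivaloyl chloride, CC(C)(C)C(=O)Cl (atoms only in intermediate 11)
Why: Mixed-anhydride N-acylation of an oxazolidinone promoted by LiCl/Et3N, in which attack should occur at the less hindered aryloxyacetyl carbonyl and the purchased auxiliary stereocentre is not touched.

Step 6
Reactants: 12 (R)-4-benzyl-3-(2-{4-[5,7-bis(benzyloxy)-4-oxo-4H-chromen-2-yl]-2,6-dimethoxyphenoxy}acetyl)oxazolidin-2-one; 13 4-(benzyloxy)benzaldehyde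
Product: 16 (R)-4-benzyl-3-[(2R,3S)-2-{4-[5,7-bis(benzyloxy)-4-oxo-4H-chromen-2-yl]-2,6-dimethoxyphenoxy}-3-[4-(benzyloxy)phenyl]-3-hydroxypropanoyl]oxazolidin-2-one, via (Z)-dibutylboron enolate 14 (not isolated), via dibutylboron aldolate 15 (not isolated)
Conditions: Bu2BOTf (2.5 equiv), Et3N (3 equiv), CH2Cl2, −78 → 0 °C; 13, −78 → 0 °C; then pH 7 buffer, MeOH, 30% H2O2, 0 °C
Reagents that add atoms: dibutylboron triflate, CCCCB(CCCC)OS(=O)(=O)C(F)(F)F (atoms only in intermediates 14 and 15)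
Why: Bu2BOTf/Et3N soft-enolises the only acidic C–H bonds of 12 (the OCH2C=O group, the future C8'') to the chelated (Z)-boron enolate 14, whose geometry is fixed by turning the bulky 2,6-dimethoxyaryloxy group away from the auxiliary; the aldehyde then binds boron and the C8''–C7'' bond forms through a closed chair Zimmerman–Traxler transition state to give aldolate 15, which buffered H2O2 releases. The reaction type is the Evans syn-glycolate aldol reaction, which is established for N-(aryloxyacetyl)oxazolidinones with alkoxybenzaldehydes on the way to aryl glycerol β-aryl ethers. No ring of the product is closed; only the transient six-membered boron chair is involved. The syn (threo) relation of C7'' and C8'' follows from the (Z)-enolate with the aldehyde aryl group pseudo-equatorial, and the absolute sense follows from the (R)-benzyl group, which in the dipole-opposed rotamer blocks one enolate face, so that (2R,3S)-16 (8''S,7''S after reduction) should result. The step needs chemoselective enolisation and an unperturbed boron transition state: ring C has no enolisable hydrogen, 13 cannot enolise, and an extra equivalent of Bu2BOTf is supplied to saturate the Lewis-basic C4=O of the pyranone.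

Step 7
Reactants: 16 syn-aldol adduct
Product: 18 5,7-bis(benzyloxy)-2-[4-({(1S,2S)-1-[4-(benzyloxy)phenyl]-1,3-dihydroxypropan-2-yl}oxy)-3,5-dimethoxyphenyl]-4H-chromen-4-one, via hydroxy aldehyde 17 (not isolated)
Conditions: NaBH4, THF/H2O (4:1), 0 °C → rt
Reagents that add atoms: none
Why: Reductive cleavage of an N-acyloxazolidinone with borohydride, in which the activated exocyclic imide carbonyl is reduced through the aldehyde to the C9'' alcohol, the vinylogous-ester carbonyl of ring C should be inert to NaBH4, and C7'' and C8'' are not involved.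

Step 8
Reactants: 18 tri-O-benzyl diol
Product: 19 (−)-(7''S,8''S)-4'',5,7-trihydroxy-3',5'-dimethoxy-4',8''-oxyflavonolignan-7'',9''-diol
Conditions: H2 (1 atm), 10% Pd/C, THF/MeOH, rt
Reagents that add atoms: none
Why: Catalytic hydrogenolysis of the three aryl benzyl ethers, whose neutral medium should spare the secondary benzylic alcohol and C2=C3 and avoids acid-induced epimerisation at C7''.

Compound list
1 | 2',4',6'-trihydroxyacetophenone | CC(=O)c1c(O)cc(O)cc1O | starting material
2 | 1-[2,4-bis(benzyloxy)-6-hydroxyphenyl]ethan-1-one | CC(=O)c1c(O)cc(OCc2ccccc2)cc1OCc1ccccc1 | intermediate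
3 | syringaldehyde (4-hydroxy-3,5-dimethoxybenzaldehyde) | COc1cc(C=O)cc(OC)c1O | starting material
4 | ethyl bromoacetate | CCOC(=O)CBr | starting material
5 | ethyl 2-(4-formyl-2,6-dimethoxyphenoxy)acetate | CCOC(=O)COc1c(OC)cc(C=O)cc1OC | intermediate
6 | potassium 2-(4-formyl-2,6-dimethoxyphenoxy)acetate (not isolated) | [K+].[O-]C(=O)COc1c(OC)cc(C=O)cc1OC | intermediate
7 | 2-(4-{(E)-3-[2,4-bis(benzyloxy)-6-hydroxyphenyl]-3-oxoprop-1-en-1-yl}-2,6-dimethoxyphenoxy)acetic acid (chalcone acid) | COc1cc(/C=C/C(=O)c2c(O)cc(OCc3ccccc3)cc2OCc2ccccc2)cc(OC)c1OCC(=O)O | intermediate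
8 | (±)-2-{4-[5,7-bis(benzyloxy)-4-oxochroman-2-yl]-2,6-dimethoxyphenoxy}acetic acid (flavanone acid, not isolated) | COc1cc(C2CC(=O)c3c(OCc4ccccc4)cc(OCc4ccccc4)cc3O2)cc(OC)c1OCC(=O)O | intermediate
9 | 2-{4-[5,7-bis(benzyloxy)-4-oxo-4H-chromen-2-yl]-2,6-dimethoxyphenoxy}acetic acid (flavone acid) | COc1cc(-c2cc(=O)c3c(OCc4ccccc4)cc(OCc4ccccc4)cc3o2)cc(OC)c1OCC(=O)O | intermediate
10 | (R)-4-benzyloxazolidin-2-one | O=C1N[C@H](Cc2ccccc2)CO1 | starting material
11 | mixed anhydride of 9 and pivalic acid (not isolated) | COc1cc(-c2cc(=O)c3c(OCc4ccccc4)cc(OCc4ccccc4)cc3o2)cc(OC)c1OCC(=O)OC(=O)C(C)(C)C | intermediate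
12 | (R)-4-benzyl-3-(2-{4-[5,7-bis(benzyloxy)-4-oxo-4H-chromen-2-yl]-2,6-dimethoxyphenoxy}acetyl)oxazolidin-2-one | COc1cc(-c2cc(=O)c3c(OCc4ccccc4)cc(OCc4ccccc4)cc3o2)cc(OC)c1OCC(=O)N1[C@H](Cc2ccccc2)COC1=O | intermediate
13 | 4-(benzyloxy)benzaldehyde | O=Cc1ccc(OCc2ccccc2)cc1 | starting material
14 | (Z)-dibutylboron enolate of 12 (not isolated) | COc1cc(-c2cc(=O)c3c(OCc4ccccc4)cc(OCc4ccccc4)cc3o2)cc(OC)c1O/C=C(\OB(CCCC)CCCC)N1[C@H](Cc2ccccc2)COC1=O | intermediate
15 | (2R,3S)-dibutylboron aldolate (not isolated) | COc1cc(-c2cc(=O)c3c(OCc4ccccc4)cc(OCc4ccccc4)cc3o2)cc(OC)c1O[C@@H](C(=O)N1[C@H](Cc2ccccc2)COC1=O)[C@@H](OB(CCCC)CCCC)c1ccc(OCc2ccccc2)cc1 | intermediate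
16 | (R)-4-benzyl-3-[(2R,3S)-2-{4-[5,7-bis(benzyloxy)-4-oxo-4H-chromen-2-yl]-2,6-dimethoxyphenoxy}-3-[4-(benzyloxy)phenyl]-3-hydroxypropanoyl]oxazolidin-2-one | COc1cc(-c2cc(=O)c3c(OCc4ccccc4)cc(OCc4ccccc4)cc3o2)cc(OC)c1O[C@@H](C(=O)N1[C@H](Cc2ccccc2)COC1=O)[C@@H](O)c1ccc(OCc2ccccc2)cc1 | intermediate
17 | (2R,3S)-2-{4-[5,7-bis(benzyloxy)-4-oxo-4H-chromen-2-yl]-2,6-dimethoxyphenoxy}-3-[4-(benzyloxy)phenyl]-3-hydroxypropanal (not isolated) | COc1cc(-c2cc(=O)c3c(OCc4ccccc4)cc(OCc4ccccc4)cc3o2)cc(OC)c1O[C@@H](C=O)[C@@H](O)c1ccc(OCc2ccccc2)cc1 | intermediate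
18 | 5,7-bis(benzyloxy)-2-[4-({(1S,2S)-1-[4-(benzyloxy)phenyl]-1,3-dihydroxypropan-2-yl}oxy)-3,5-dimethoxyphenyl]-4H-chromen-4-one | COc1cc(-c2cc(=O)c3c(OCc4ccccc4)cc(OCc4ccccc4)cc3o2)cc(OC)c1O[C@@H](CO)[C@@H](O)c1ccc(OCc2ccccc2)cc1 | intermediate
19 | (−)-(7''S,8''S)-4'',5,7-trihydroxy-3',5'-dimethoxy-4',8''-oxyflavonolignan-7'',9''-diol | COc1cc(-c2cc(=O)c3c(O)cc(O)cc3o2)cc(OC)c1O[C@@H](CO)[C@@H](O)c1ccc(O)cc1 | target

Total step count: 8. Longest linear sequence: 7 steps (3 → 19 through steps 2–8; 1 → 19 through steps 1 and 3–8 is equally long).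

Steps most likely to fail

Step 6 (key aldol).
- **What may go wrong:** The Lewis-basic pyranone carbonyl may sequester the boron triflate. Enolisation of the sparingly soluble imide may stay incomplete at low temperature. A boron-loaded ring C may erode facial selectivity or lose the peri 5-O-benzyl group.
- **Fallback:** It sets out from 9 and returns at 18. It forms the same C7''–C8'' bond without stereocontrol and sets both centres afterwards by dynamic kinetic resolution.
  - Acid 9 is esterified (MeI, K2CO3, DMF) to the methyl ester F1.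
  - The lithium enolate of F1 (LiHMDS, 2 equiv, THF, −78 °C) is C-acylated with commercial 4-(benzyloxy)benzoyl chloride in a crossed Claisen condensation. This gives the racemic, configurationally labile β-keto ester F2.
  - Noyori asymmetric transfer hydrogenation follows (RuCl(p-cymene)[(R,R)-TsDPEN], HCO2H/Et3N, CH2Cl2, 30 °C). This reaction type is known to turn α-alkoxy β-aryl β-keto esters into syn products. It should funnel both enantiomers into the syn-(2R,3S)-hydroxy ester F3.
  - LiBH4 (THF, 0 °C) then reduces F3 to 18.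

Step 8 (global hydrogenolysis).
- **What may go wrong:** Over-reduction may compete with the cleavage of three benzyl ethers, either as hydrogenolysis of the electron-rich benzylic C7''–O bond or as saturation of C2=C3 in ring C.
- **Fallback:** It sets out from 12 and returns at 19. It moves the hydrogenolysis to a stage where no benzylic alcohol exists and ends with a fluoride deprotection.
  - Imide 12 is debenzylated (H2, Pd/C, THF) to the 5,7-dihydroxy imide F4.
  - TBSCl/imidazole (DMF) silylates the 7-OH to the 7-O-TBS imide F5, and the chelated 5-OH stays free.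
  - The boron aldol reaction of step 6 is run with one more equivalent of Bu2BOTf and Et3N for the 5-OH, and with commercial 4-(tert-butyldimethylsilyloxy)benzaldehyde as acceptor. It should give the bis-silyl syn-aldol adduct F6.
  - NaBH4 (THF/H2O) gives the bis-silyl diol F7.
  - Et3N·3HF (THF, 0 °C) frees 19.

Step 7 (reductive removal of the auxiliary).
- **What may go wrong:** Hydride may attack the endocyclic carbamate carbonyl, because the exocyclic one is shielded by the di-ortho-substituted aryloxy group. The basic medium may also trigger retro-aldol cleavage with loss of diastereomeric purity.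
- **Fallback:** It sets out from 16 and returns at 18. The auxiliary is first removed hydrolytically, and an activated acid is then reduced.
  - LiOH/H2O2 (THF/H2O, 0 °C), which is selective for the exocyclic carbonyl, gives the hydroxy acid F8.
  - Isobutyl chloroformate/N-methylmorpholine (THF, −15 °C) gives the mixed carbonic anhydride F9.
  - NaBH4 in water (−15 → 0 °C) should quickly reduce F9 to 18.

Further compounds
F1 | step 6 | methyl 2-{4-[5,7-bis(benzyloxy)-4-oxo-4H-chromen-2-yl]-2,6-dimethoxyphenoxy}acetate | COc1cc(-c2cc(=O)c3c(OCc4ccccc4)cc(OCc4ccccc4)cc3o2)cc(OC)c1OCC(=O)OC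
F2 | step 6 | methyl (±)-2-{4-[5,7-bis(benzyloxy)-4-oxo-4H-chromen-2-yl]-2,6-dimethoxyphenoxy}-3-[4-(benzyloxy)phenyl]-3-oxopropanoate | COc1cc(-c2cc(=O)c3c(OCc4ccccc4)cc(OCc4ccccc4)cc3o2)cc(OC)c1OC(C(=O)OC)C(=O)c1ccc(OCc2ccccc2)cc1
F3 | step 6 | methyl (2R,3S)-2-{4-[5,7-bis(benzyloxy)-4-oxo-4H-chromen-2-yl]-2,6-dimethoxyphenoxy}-3-[4-(benzyloxy)phenyl]-3-hydroxypropanoate | COc1cc(-c2cc(=O)c3c(OCc4ccccc4)cc(OCc4ccccc4)cc3o2)cc(OC)c1O[C@@H](C(=O)OC)[C@@H](O)c1ccc(OCc2ccccc2)cc1
F4 | step 8 | (R)-4-benzyl-3-{2-[4-(5,7-dihydroxy-4-oxo-4H-chromen-2-yl)-2,6-dimethoxyphenoxy]acetyl}oxazolidin-2-one | COc1cc(-c2cc(=O)c3c(O)cc(O)cc3o2)cc(OC)c1OCC(=O)N1[C@H](Cc2ccccc2)COC1=O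
F5 | step 8 | (R)-4-benzyl-3-(2-{4-[7-(tert-butyldimethylsilyloxy)-5-hydroxy-4-oxo-4H-chromen-2-yl]-2,6-dimethoxyphenoxy}acetyl)oxazolidin-2-one | COc1cc(-c2cc(=O)c3c(O)cc(O[Si](C)(C)C(C)(C)C)cc3o2)cc(OC)c1OCC(=O)N1[C@H](Cc2ccccc2)COC1=O
F6 | step 8 | (R)-4-benzyl-3-[(2R,3S)-2-{4-[7-(tert-butyldimethylsilyloxy)-5-hydroxy-4-oxo-4H-chromen-2-yl]-2,6-dimethoxyphenoxy}-3-[4-(tert-butyldimethylsilyloxy)phenyl]-3-hydroxypropanoyl]oxazolidin-2-one | COc1cc(-c2cc(=O)c3c(O)cc(O[Si](C)(C)C(C)(C)C)cc3o2)cc(OC)c1O[C@@H](C(=O)N1[C@H](Cc2ccccc2)COC1=O)[C@@H](O)c1ccc(O[Si](C)(C)C(C)(C)C)cc1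
F7 | step 8 | 7-(tert-butyldimethylsilyloxy)-2-[4-({(1S,2S)-1-[4-(tert-butyldimethylsilyloxy)phenyl]-1,3-dihydroxypropan-2-yl}oxy)-3,5-dimethoxyphenyl]-5-hydroxy-4H-chromen-4-one | COc1cc(-c2cc(=O)c3c(O)cc(O[Si](C)(C)C(C)(C)C)cc3o2)cc(OC)c1O[C@@H](CO)[C@@H](O)c1ccc(O[Si](C)(C)C(C)(C)C)cc1
F8 | step 7 | (2R,3S)-2-{4-[5,7-bis(benzyloxy)-4-oxo-4H-chromen-2-yl]-2,6-dimethoxyphenoxy}-3-[4-(benzyloxy)phenyl]-3-hydroxypropanoic acid | COc1cc(-c2cc(=O)c3c(OCc4ccccc4)cc(OCc4ccccc4)cc3o2)cc(OC)c1O[C@@H](C(=O)O)[C@@H](O)c1ccc(OCc2ccccc2)cc1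
F9 | step 7 | mixed anhydride of F8 and isobutyl hydrogen carbonate | COc1cc(-c2cc(=O)c3c(OCc4ccccc4)cc(OCc4ccccc4)cc3o2)cc(OC)c1O[C@@H](C(=O)OC(=O)OCC(C)C)[C@@H](O)c1ccc(OCc2ccccc2)cc1
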